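## The problem

Compound **32** is (–)-epicatechin joined through C4 (β face) to C6' of a (–)-epigallocatechin unit that carries galloyl esters on O3' and on the 3''-oxygen of ring E. Unprimed atoms with rings A, C and B belong to the upper unit, primed atoms with benzo ring D and pyran ring F to the lower unit, and doubly primed atoms to pyrogallol ring E. The ring junction is the first difficulty: C4 must bond to the ring D carbon flanked by two oxygens, whereas an intact flavan-3-ol captures a flavan-4-yl cation mainly at C8', so the 4→6 pattern has to follow from connectivity. Of the five stereocentres, C2 and C3 come with (–)-epicatechin and the C3 oxygen sends the C4 substituent to the opposite face. C2' and C3' are too remote to be controlled by the upper unit and need a reagent-controlled step, and their cis relationship is the one that invertive or cationic closures at C2' do not give. The C4–C6' bond is cleaved by acid, C2 epimerises and the polyphenol oxidises in base once phenols are free, and a galloyl ester on ring E can migrate to a neighbouring free hydroxyl, so all phenols stay benzylated and the esters are attached in the last step but one. Only two of the eleven hydroxyls of the parent dimer are acylated, so O3' and O3'' need protection orthogonal to benzyl. The enabling feature is that 2',3'-cis ring F equals the syn pattern of the open chain C4'–C3'(O)–C2'(O)–ring E, provided the C2' oxygen becomes O1' by bonding to C8a' with no bond to C2' broken; C8a' is the oxygen-bearing carbon para to C6' in a ring D that derives from a symmetric phloroglucinol diether.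

## Retrosynthesis

**32 ⇒ 31.** The fifteen O–benzyl bonds are cut last. Benzyl is preferred to silyl or acetal protection because one neutral hydrogenolysis frees every phenol and the C3 alcohol without acid or base. The forward step must leave both esters and the benzylic ring oxygens intact.

**31 ⇒ 29 + 30, and 29 ⇒ 27.** Both ester C–O bonds are cut, so one acid (**30**) supplies both galloyl groups and only O3' and O3'' are free in **29**. Carrying an ester on O3' through ring closure was rejected because it would migrate to the neighbouring C2' alkoxide. **29** comes from **27** by removing two methoxymethyl (MOM) groups, which one buffered reagent should cleave at both the aryl and the alkyl oxygen without strong acid.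

**27 ⇒ 26.** The O1'–C8a' bond is cut. The neighbouring cut at O1'–C2' (phenol oxygen attacking an activated benzylic carbon) inverts or ionises C2' and leads to the trans series. The chosen cut leaves C2' and C3' untouched, so the precursor is simply an open-chain syn diol monoether beside an aryl triflate. The forward reaction must form a C–O bond at an electron-rich aryl carbon from a secondary alkoxide without β-hydride loss.

**26 ⇒ 25 ⇒ 24.** These are functional-group changes only. The C2' oxygen travels as a silyl ether through the C–C bond formations and is released after the ring D phenol of **24** has been triflated, so that only one oxygen is ever free when an electrophile is present.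

**24 ⇒ 23 ⇒ 8 + 21.** The C4a'–C4' bond is cut. The free phenol of **8** delivers aldehyde **21** to its own ortho carbon; both ortho carbons are constitutionally equivalent and ring A has no free phenol to compete. The carbinol formed at C4' in **23** is then removed. A cut at C3'–C4' would need an α-alkoxy carbanion. Dihydroxylation of a 1,3-diarylpropene would give a diol whose two hydroxyls cannot be told apart, whereas **21** arrives with O3' masked and O2' differentiated.

**21 ⇒ 19 ⇒ 18 ⇒ 13 + 15.** The C2'–C3' bond is cut. One alkoxyallylboration of aldehyde **13** sets both stereocentres, gives the syn relationship and delivers O3' as its MOM ether with O2' free. Oxidative cleavage of the vinyl group then exposes C4' as the aldehyde. The forward step needs reagent control of the aldehyde face and a (Z)-configured γ-alkoxyallyl unit.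

**13 ⇒ 12 ⇒ 11 ⇒ 10 ⇒ 9, and 15 ⇒ 14.** Ring E comes from methyl gallate (**9**) by partial benzylation, which leaves one meta hydroxyl for the MOM group, and adjustment of the ester to the aldehyde. The allyl ether **15** is one step from allyl alcohol (**14**).

**8 ⇒ 7 ⇒ 4 + 6.** The C4–C6' bond is cut. The arylation is done on the symmetric silyl ether **6** before any chain is present, so attack para to the silyloxy group gives a product whose regiochemistry is fixed by symmetry; the oxygen para to the new bond later becomes O1'. Arylating a finished lower flavan would favour C8'. The forward reaction needs 4β selectivity, which the C3 benzyloxy group provides, and para selectivity, for which the bulky silyl group is chosen.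

**4 ⇒ 3 ⇒ 2 ⇒ 1, and 6 ⇒ 5.** The C4 leaving group is introduced by benzylic oxidation of benzylated (–)-epicatechin (**1**). O3 is benzylated so that it stays out of the late acylation. **6** is the silyl ether of commercial **5**.

## Roads not taken

**Alternative 1:** Ring D itself is cut (C5'–C6', C7'–C8' and C4a'–C5'). The partners are the pyran-fused cyclobutenone **A2**, which already carries ring E and both protected gallates, and the upper-unit siloxyalkyne **A3**. On heating, **A2** opens in a four-electron electrocyclic step and adds across the alkyne of **A3**; a second opening and a six-electron closure give phenol **A1**.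
- Merits: the alkyne carbon bearing the epicatechin unit ends between the two ring D oxygens, so the 4→6 pattern needs no regioselective arylation. The two halves meet late and fully elaborated. **A1** is two deprotections from **32**. In convergence and regiochemical certainty this road is better than the chosen one.
- Weak points: **A2** is a strained enol-ether cyclobutenone that must already contain the cis C2'/C3' pair, so the central stereochemical problem is moved into its preparation. **A3** needs a C4-alkynyl epicatechin and conversion of a terminal alkyne into a siloxyalkyne beside a hindered, ionisable C4. The annulation must tolerate a β-oxygenated secondary substituent on the alkyne and two aryl esters at elevated temperature.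
- Comparison: the chosen plan sets against this intermediates reached by standard reactions from purchasable materials and a ring closure that transfers, rather than presupposes, the cis relationship. With **A2** and **A3** included, Alternative 1 is unlikely to be shorter.

**Alternative 2:** Ring C is cut at C3–C4 and O1–C2, so the upper heterocycle is built onto a finished lower flavan. A chiral phosphoric acid dehydrates the ortho-hydroxy diarylcarbinol **A5** to the ortho-quinone methide **A6**, which adds the (Z)-styrylboronate **A7** to give boronate **A4**. Oxidation of the C–B bond would give the C3 hydroxyl with retention.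
- Merits: three stereocentres and a ring are formed in one step and the (Z)-alkene encodes 2,3-cis. The road does not depend on natural epicatechin, so ring B analogues are open. In that flexibility it is better than the chosen plan, which is tied to the chiral pool.
- Weak points: C2, C3 and C4 must all be set by a catalyst working against a remote chiral lower unit. The 3,4-trans relationship depends on the geometry of **A6**, which bears a very hindered 2,6-dialkoxyaryl group. Vinylboronates are weak partners for such heterodienes and the (Z)-alkene can isomerise under acid. The lower unit must first be functionalised selectively at C6' and made with its own cis ring F, which this road does not address.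
- Comparison: the chosen plan takes C2 and C3 from (–)-epicatechin at no cost, obtains C4 by inherent anti addition, and puts its effort into ring F, which Alternative 2 leaves open.

**Alternative 3:** Ring F is cut at C2'–C3' and O1'–C2'. A triazolium-derived carbene turns the ring E aldehyde **A10** into an acyl anion equivalent that adds to the ring-opened hydroxy-aldehyde form of lactol **A9**. The ring D phenol then closes onto the new ketone to give hemiketal **A8**.
- Merits: this is the shortest way to a ring F skeleton. The partners are simple, the ring D side chain needs only two carbons, and no triflate, palladium or O3' protection is required. In step economy up to ring F it is better than the chosen plan.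
- Weak points: an electron-rich aryl aldehyde is a sluggish acyl donor and the acceptor is an enolisable arylacetaldehyde, so self-condensation and aldol pathways compete. The C3' centre formed lies next to a ketone or hemiketal carbon and can epimerise. C2' is not set at all: **A8** must still be reduced through a cyclic oxocarbenium ion, under acid that endangers the C4–C6' bond, and hydride delivery there is expected to favour the 2',3'-trans isomer.
- Comparison: the chosen plan spends more steps on the chain (aldehyde **21**, hydroxyalkylation, deoxygenation, triflation). In return both lower-unit stereocentres are fixed by a well-understood reagent before ring closure and are not touched afterwards.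

Key step: step 19

## Steps

Assumption: the γ-alkoxyallyl-diisopinocampheylborane made from (+)-α-pinene is taken to add to the Si face of aryl aldehydes, as the parent allyl reagent does, and **5**, **30**, (–)-Ipc2BOMe and RockPhos are taken as purchasable.

Step 1
Reactants: 1 (–)-epicatechin
Product: 2 5,7,3',4'-tetra-O-benzyl-(–)-epicatechin
Conditions: BnBr, K2CO3, DMF, 0 °C to rt
Reagents that add atoms: benzyl bromide, BrCc1ccccc1
Why: Williamson etherification of the four phenols only; carbonate does not deprotonate the C3 alcohol and the low temperature limits base-induced epimerisation at C2.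

Step 2
Reactants: 2 5,7,3',4'-tetra-O-benzyl-(–)-epicatechin
Product: 3 5,7,3',4'-tetra-O-benzyl-4β-(2-ethoxyethoxy)epicatechin
Conditions: DDQ, 2-ethoxyethanol, CH2Cl2, rt
Reagents that add atoms: 2-ethoxyethanol, OCCOCC
Why: Quinone-mediated benzylic oxidation; hydride abstraction from C4 gives a cation stabilised by the ring A ether oxygens, and the alcohol adds anti to the C3 hydroxyl, which sets the 4β (3,4-trans) ether.

Step 3
Reactants: 3 5,7,3',4'-tetra-O-benzyl-4β-(2-ethoxyethoxy)epicatechin
Product: 4 3,5,7,3',4'-penta-O-benzyl-4β-(2-ethoxyethoxy)epicatechin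
Conditions: NaH, BnBr, Bu4NI (cat.), DMF, 0 °C to rt
Reagents that add atoms: benzyl bromide, BrCc1ccccc1
Why: Williamson etherification of the secondary alcohol; the C4 ether is stable to base, and the O3 benzyl group keeps this oxygen out of the late acylation and falls in the last step.

Step 4
Reactants: 5 3,5-bis(benzyloxy)phenol
Product: 6 [3,5-bis(benzyloxy)phenoxy]triisopropylsilane
Conditions: i-Pr3SiCl, imidazole, DMF, rt
Reagents that add atoms: chlorotriisopropylsilane, CC(C)[Si](Cl)(C(C)C)C(C)C
Why: Imidazole-promoted silylation of the phenol; the triisopropylsilyl group is chosen because its bulk screens the two flanking ring carbons in the next step.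

Step 5
Reactants: 4 3,5,7,3',4'-penta-O-benzyl-4β-(2-ethoxyethoxy)epicatechin; 6 [3,5-bis(benzyloxy)phenoxy]triisopropylsilane
Product: 7 4-(3,5,7,3',4'-penta-O-benzylepicatechin-4β-yl)-3,5-bis(benzyloxy)phenyl triisopropylsilyl ether
Conditions: 6 (3 equiv), TMSOTf (0.5 equiv), CH2Cl2, –78 to –40 °C
Reagents that add atoms: none
Why: Friedel–Crafts arylation through the ring A-stabilised C4 cation; the arene enters anti to the C3 benzyloxy group (4β, 3,4-trans) and should attack the carbon para to the silyloxy group because the bulky silyl group screens both of its ortho carbons, while excess 6 suppresses self-condensation of 4.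

Step 6
Reactants: 7 4-(3,5,7,3',4'-penta-O-benzylepicatechin-4β-yl)-3,5-bis(benzyloxy)phenyl triisopropylsilyl ether
Product: 8 4-(3,5,7,3',4'-penta-O-benzylepicatechin-4β-yl)-3,5-bis(benzyloxy)phenol
Conditions: TBAF, THF, 0 °C; aq NH4Cl
Reagents that add atoms: none
Why: Fluoride cleavage of the aryl silyl ether; benzyl ethers and the C4–aryl bond are inert, and the symmetry of the ring D signals should confirm the site of arylation.

Step 7
Reactants: 9 methyl gallate
Product: 10 methyl 3,4-bis(benzyloxy)-5-hydroxybenzoate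
Conditions: BnBr (2 equiv), K2CO3, DMF, rt
Reagents that add atoms: benzyl bromide, BrCc1ccccc1
Why: Partial Williamson etherification; the 4-hydroxyl para to the ester is the most acidic and reacts first, after which either equivalent meta hydroxyl gives the same 3,4-dibenzyl ether, to be separated from mono- and tribenzyl material.

Step 8
Reactants: 10 methyl 3,4-bis(benzyloxy)-5-hydroxybenzoate
Product: 11 methyl 3,4-bis(benzyloxy)-5-(methoxymethoxy)benzoate
Conditions: MOMCl, i-Pr2NEt, CH2Cl2, 0 °C to rt
Reagents that add atoms: chloromethyl methyl ether, COCCl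
Why: Acetal protection of the remaining phenol by alkylation; this MOM group marks the ring E oxygen that will later carry a galloyl group.

Step 9
Reactants: 11 methyl 3,4-bis(benzyloxy)-5-(methoxymethoxy)benzoate
Product: 12 [3,4-bis(benzyloxy)-5-(methoxymethoxy)phenyl]methanol
Conditions: LiAlH4, THF, 0 °C
Reagents that add atoms: none
Why: Hydride reduction of the ester to the benzylic alcohol; aryl ethers and the acetal are inert.

Step 10
Reactants: 12 [3,4-bis(benzyloxy)-5-(methoxymethoxy)phenyl]methanol
Product: 13 3,4-bis(benzyloxy)-5-(methoxymethoxy)benzaldehyde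
Conditions: MnO2, CH2Cl2, rt
Reagents that add atoms: none
Why: Selective oxidation of a benzylic alcohol by MnO2, which stops at the aldehyde.

Step 11
Reactants: 14 allyl alcohol
Product: 15 allyl methoxymethyl ether
Conditions: MOMCl, i-Pr2NEt, CH2Cl2, 0 °C to rt
Reagents that add atoms: chloromethyl methyl ether, COCCl
Why: Acetal formation by O-alkylation; the MOM oxygen later chelates lithium and fixes the (Z) geometry of the metalated allyl ether.

Step 12
Reactants: 15 allyl methoxymethyl ether; 13 3,4-bis(benzyloxy)-5-(methoxymethoxy)benzaldehyde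
Product: 18 (1R,2R)-1-[3,4-bis(benzyloxy)-5-(methoxymethoxy)phenyl]-2-(methoxymethoxy)but-3-en-1-ol, via (Z)-alkoxyallyl-diisopinocampheylborane 16 (not isolated), via borinate ester 17 (not isolated)
Conditions: s-BuLi, THF, –78 °C; (–)-Ipc2BOMe; BF3·OEt2; then 13, –78 °C; NaOH, H2O2
Reagents that add atoms: none
Why: Brown alkoxyallylboration; the chelated (Z)-γ-alkoxyallyl unit reacts through a chair six-membered transition state, which gives the syn relationship, and the isopinocampheyl groups derived from (+)-α-pinene direct attack to the Si face of the aldehyde, which sets C2' and C3' as R,R with O3' masked and O2' free.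

Step 13
Reactants: 18 (1R,2R)-1-[3,4-bis(benzyloxy)-5-(methoxymethoxy)phenyl]-2-(methoxymethoxy)but-3-en-1-ol
Product: 19 tert-butyldimethylsilyl ether of 18 at the benzylic oxygen
Conditions: TBSCl, imidazole, DMF, rt
Reagents that add atoms: tert-butyldimethylsilyl chloride, CC(C)(C)[Si](C)(C)Cl
Why: Silylation of the secondary alcohol under imidazole catalysis, which avoids silyl triflates that could attack the MOM acetals; the silyl ether is the temporary mask for O2'.

Step 14
Reactants: 19 tert-butyldimethylsilyl ether of 18 at the benzylic oxygen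
Product: 21 (2S,3R)-3-[3,4-bis(benzyloxy)-5-(methoxymethoxy)phenyl]-3-(tert-butyldimethylsilyloxy)-2-(methoxymethoxy)propanal, via vicinal diol 20 (not isolated)
Conditions: OsO4 (cat.), NaIO4, 2,6-lutidine, dioxane/H2O, rt
Reagents that add atoms: osmium tetroxide, O=[Os](=O)(=O)=O; sodium periodate, [Na+].[O-]I(=O)(=O)=O
Why: Lemieux–Johnson oxidative cleavage of the terminal alkene; the buffered, near-neutral medium leaves the α-alkoxy stereocentre and the benzyl ethers alone, and the vinyl carbon becomes C4'.

Step 15
Reactants: 8 4-(3,5,7,3',4'-penta-O-benzylepicatechin-4β-yl)-3,5-bis(benzyloxy)phenol; 21 (2S,3R)-3-[3,4-bis(benzyloxy)-5-(methoxymethoxy)phenyl]-3-(tert-butyldimethylsilyloxy)-2-(methoxymethoxy)propanal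
Product: 23 ortho-(1-hydroxyalkyl)phenol from 8 and 21 (C4' carbinol epimers), via bromomagnesium phenoxide 22 (not isolated)
Conditions: 8, EtMgBr, Et2O, 0 °C; solvent change to CH2Cl2; 21, rt; aq NH4Cl
Reagents that add atoms: none
Why: Ortho-specific hydroxyalkylation of a magnesium phenoxide (aldol-type C-alkylation); magnesium binds the aldehyde and delivers it to the adjacent ring carbon through a six-membered chelate, the two ortho carbons of 8 are constitutionally equivalent, ring A has no free phenol, and the new carbinol centre is removed in the next step.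

Step 16
Reactants: 23 ortho-(1-hydroxyalkyl)phenol from 8 and 21 (C4' carbinol epimers)
Product: 24 ortho-alkylphenol with the chain CH2–CH(OMOM)–CH(OTBS)–ring E (C3' R and C2' R)
Conditions: Et3SiH, CF3CO2H, CH2Cl2, –40 °C
Reagents that add atoms: none
Why: Ionic hydrogenation; the C4' hydroxyl lies ortho and para to three ring D oxygens and ionises under mild acid to a quinone-methide-like cation that the silane reduces, while the less activated C2' silyl ether and the acetals should persist at low temperature.

Step 17
Reactants: 24 ortho-alkylphenol with the chain CH2–CH(OMOM)–CH(OTBS)–ring E (C3' R and C2' R)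
Product: 25 aryl triflate of 24 at the ring D oxygen
Conditions: PhNTf2, Et3N, DMAP (cat.), CH2Cl2, rt
Reagents that add atoms: N-phenylbis(trifluoromethanesulfonimide), O=S(=O)(N(c1ccccc1)S(=O)(=O)C(F)(F)F)C(F)(F)F
Why: Sulfonylation of the only free hydroxyl with a mild triflyl donor; the triflate now stands para to C6' and ortho to the chain.

Step 18
Reactants: 25 aryl triflate of 24 at the ring D oxygen
Product: 26 ring D aryl triflate with the chain CH2–CH(OMOM)–CH(OH)–ring E (C3' R and C2' R; syn)
Conditions: HF·pyridine, pyridine, THF, 0 °C to rt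
Reagents that add atoms: none
Why: Fluoride-mediated desilylation under buffered acidic conditions, which spare the aryl triflate (labile to basic fluoride), the MOM acetals and the benzyl ethers.

Step 19
Reactants: 26 ring D aryl triflate with the chain CH2–CH(OMOM)–CH(OH)–ring E (C3' R and C2' R; syn)
Product: 27 3,5,7,3',4'-penta-O-benzylepicatechin-(4β→6)-5,7,4',5'-tetra-O-benzyl-3,3'-bis-O-(methoxymethyl)epigallocatechin
Conditions: Pd2(dba)3 (5 mol %), RockPhos (12 mol %), Cs2CO3, toluene, 90 °C
Reagents that add atoms: none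
Why: Buchwald–Hartwig-type intramolecular aryl etherification: zerovalent palladium carrying the bulky di-tert-butyl biarylphosphine inserts into the C8a'–OTf bond, Cs2CO3 deprotonates the C2' hydroxyl so that the alkoxide replaces triflate on divalent palladium, and C–O reductive elimination from the seven-membered oxapalladacycle (Pd, C8a', C4a', C4', C3', C2', O) forms O1'–C8a'. The closest known reaction type is the palladium-catalysed cyclisation of secondary alcohols onto aryl halides or sulfonates, which gives chromans without loss of configuration at the carbinol carbon. Six-membered ring F closes in a 6-exo sense by attack of the tethered oxygen on the metalated aryl carbon. No stereocentre is created: C2' and C3' keep the syn relationship set in step 12 because no bond to either carbon is broken, so syn becomes 2',3'-cis. The step needs reductive elimination to outrun β-hydride elimination from the secondary alkoxide, which the hindered electron-rich ligand promotes and which is more demanding here because the aryl group on palladium is electron-rich. The MOM ether on O3' excludes a five-membered ring, and the triflate para to C6' fixes the 4→6 pattern.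

Step 20
Reactants: 27 3,5,7,3',4'-penta-O-benzylepicatechin-(4β→6)-5,7,4',5'-tetra-O-benzyl-3,3'-bis-O-(methoxymethyl)epigallocatechin
Product: 29 3,5,7,3',4'-penta-O-benzylepicatechin-(4β→6)-5,7,4',5'-tetra-O-benzylepigallocatechin, via silyl ether pyridinium salt 28 (not isolated)
Conditions: TMSOTf, 2,2'-bipyridyl, CH2Cl2, 0 °C to rt; then H2O, aq NaHCO3
Reagents that add atoms: none
Why: Silyl triflate/2,2'-bipyridyl cleavage of MOM acetals; the alkyl acetal is converted into a pyridinium acetal and the aryl acetal into a silyl ether, both hydrolysed by water, and the buffered medium contains no free strong acid that could break the C4–C6' bond or benzyl ethers.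

Step 21
Reactants: 29 3,5,7,3',4'-penta-O-benzylepicatechin-(4β→6)-5,7,4',5'-tetra-O-benzylepigallocatechin; 30 3,4,5-tris(benzyloxy)benzoic acid
Product: 31 pentadeca-O-benzyl derivative of 32
Conditions: 30 (3 equiv), EDC·HCl, DMAP, CH2Cl2, rt
Reagents that add atoms: none
Why: Steglich esterification of the only two free hydroxyls (axial C3' alcohol and ring E phenol) through the acylpyridinium species; no other oxygen is free, so the positions of both esters are fixed.

Step 22
Reactants: 31 pentadeca-O-benzyl derivative of 32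
Product: 32 (–)-epicatechin-(4β→6)-(–)-epigallocatechin 3,3'-di-O-gallate
Conditions: H2 (1 atm), Pd(OH)2/C, THF/MeOH, rt
Reagents that add atoms: none
Why: Catalytic hydrogenolysis of fifteen benzyl ethers under neutral conditions; esters are inert, and a short reaction time without base limits opening of the benzylic ring ethers and migration of the ring E ester.

## Compound list

1 | (–)-epicatechin, (2R,3R) | C1c2c(O)cc(O)cc2O[C@H](c2ccc(O)c(O)c2)[C@@H]1O | starting material
2 | 5,7,3',4'-tetra-O-benzyl-(–)-epicatechin (free 3-OH) | C1c2c(OCc9ccccc9)cc(OCc9ccccc9)cc2O[C@H](c2ccc(OCc9ccccc9)c(OCc9ccccc9)c2)[C@@H]1O | intermediate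
3 | 5,7,3',4'-tetra-O-benzyl-4β-(2-ethoxyethoxy)epicatechin (2,3-cis, 3,4-trans) | CCOCCO[C@H]4c5c(OCc9ccccc9)cc(OCc9ccccc9)cc5O[C@H](c5ccc(OCc9ccccc9)c(OCc9ccccc9)c5)[C@@H]4O | intermediate
4 | 3,5,7,3',4'-penta-O-benzyl-4β-(2-ethoxyethoxy)epicatechin | CCOCCO[C@H]4c5c(OCc9ccccc9)cc(OCc9ccccc9)cc5O[C@H](c5ccc(OCc9ccccc9)c(OCc9ccccc9)c5)[C@@H]4OCc9ccccc9 | intermediate
5 | 3,5-bis(benzyloxy)phenol | Oc1cc(OCc2ccccc2)cc(OCc2ccccc2)c1 | starting material
6 | [3,5-bis(benzyloxy)phenoxy]triisopropylsilane | CC(C)[Si](C(C)C)(C(C)C)Oc1cc(OCc2ccccc2)cc(OCc2ccccc2)c1 | intermediate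
7 | 4-(3,5,7,3',4'-penta-O-benzylepicatechin-4β-yl)-3,5-bis(benzyloxy)phenyl triisopropylsilyl ether (3,4-trans) | CC(C)[Si](C(C)C)(C(C)C)Oc1cc(OCc9ccccc9)c([C@H]4c5c(OCc9ccccc9)cc(OCc9ccccc9)cc5O[C@H](c5ccc(OCc9ccccc9)c(OCc9ccccc9)c5)[C@@H]4OCc9ccccc9)c(OCc9ccccc9)c1 | intermediate
8 | 4-(3,5,7,3',4'-penta-O-benzylepicatechin-4β-yl)-3,5-bis(benzyloxy)phenol | Oc1cc(OCc9ccccc9)c([C@H]4c5c(OCc9ccccc9)cc(OCc9ccccc9)cc5O[C@H](c5ccc(OCc9ccccc9)c(OCc9ccccc9)c5)[C@@H]4OCc9ccccc9)c(OCc9ccccc9)c1 | intermediate
9 | methyl gallate | COC(=O)c1cc(O)c(O)c(O)c1 | starting material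
10 | methyl 3,4-bis(benzyloxy)-5-hydroxybenzoate | COC(=O)c1cc(O)c(OCc2ccccc2)c(OCc2ccccc2)c1 | intermediate
11 | methyl 3,4-bis(benzyloxy)-5-(methoxymethoxy)benzoate | COCOc1cc(C(=O)OC)cc(OCc2ccccc2)c1OCc2ccccc2 | intermediate
12 | [3,4-bis(benzyloxy)-5-(methoxymethoxy)phenyl]methanol | COCOc1cc(CO)cc(OCc2ccccc2)c1OCc2ccccc2 | intermediate
13 | 3,4-bis(benzyloxy)-5-(methoxymethoxy)benzaldehyde | COCOc1cc(C=O)cc(OCc2ccccc2)c1OCc2ccccc2 | intermediate
14 | allyl alcohol | C=CCO | starting material
15 | allyl methoxymethyl ether | C=CCOCOC | intermediate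
16 | [(Z)-3-(methoxymethoxy)prop-2-en-1-yl]diisopinocampheylborane, isopinocampheyl groups from (+)-α-pinene (formed in the flask) | COCO/C=C\CB([C@@H]1C[C@@H]2C[C@H]([C@H]1C)C2(C)C)[C@@H]1C[C@@H]2C[C@H]([C@H]1C)C2(C)C | intermediate
17 | O-(diisopinocampheylboryl) derivative of 18 (borinate ester, formed in the flask) | COCOc1cc([C@@H](OB([C@@H]2C[C@@H]3C[C@H]([C@H]2C)C3(C)C)[C@@H]2C[C@@H]3C[C@H]([C@H]2C)C3(C)C)[C@H](OCOC)C=C)cc(OCc9ccccc9)c1OCc9ccccc9 | intermediate
18 | (1R,2R)-1-[3,4-bis(benzyloxy)-5-(methoxymethoxy)phenyl]-2-(methoxymethoxy)but-3-en-1-ol (syn) | COCOc1cc([C@@H](O)[C@H](OCOC)C=C)cc(OCc9ccccc9)c1OCc9ccccc9 | intermediate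
19 | (1R,2R)-1-[3,4-bis(benzyloxy)-5-(methoxymethoxy)phenyl]-1-(tert-butyldimethylsilyloxy)-2-(methoxymethoxy)but-3-ene | COCOc1cc([C@@H](O[Si](C)(C)C(C)(C)C)[C@H](OCOC)C=C)cc(OCc9ccccc9)c1OCc9ccccc9 | intermediate
20 | vicinal diol from dihydroxylation of the vinyl group of 19 (both carbinol epimers, formed in the flask) | COCOc1cc([C@@H](O[Si](C)(C)C(C)(C)C)[C@H](OCOC)C(O)CO)cc(OCc9ccccc9)c1OCc9ccccc9 | intermediate
21 | (2S,3R)-3-[3,4-bis(benzyloxy)-5-(methoxymethoxy)phenyl]-3-(tert-butyldimethylsilyloxy)-2-(methoxymethoxy)propanal | COCOc1cc([C@@H](O[Si](C)(C)C(C)(C)C)[C@H](OCOC)C=O)cc(OCc9ccccc9)c1OCc9ccccc9 | intermediate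
22 | bromomagnesium phenoxide of 8 (formed in the flask) | Br[Mg]Oc1cc(OCc9ccccc9)c([C@H]4c5c(OCc9ccccc9)cc(OCc9ccccc9)cc5O[C@H](c5ccc(OCc9ccccc9)c(OCc9ccccc9)c5)[C@@H]4OCc9ccccc9)c(OCc9ccccc9)c1 | intermediate
23 | phenol 8 bearing at one ortho carbon the chain CH(OH)–CH(OMOM)–CH(OTBS)–[3,4-bis(benzyloxy)-5-(methoxymethoxy)phenyl]; C4' carbinol epimers, the other two chain centres as in 21 | COCOc1cc([C@@H](O[Si](C)(C)C(C)(C)C)[C@H](OCOC)C(O)c3c(O)cc(OCc9ccccc9)c([C@H]4c5c(OCc9ccccc9)cc(OCc9ccccc9)cc5O[C@H](c5ccc(OCc9ccccc9)c(OCc9ccccc9)c5)[C@@H]4OCc9ccccc9)c3OCc9ccccc9)cc(OCc9ccccc9)c1OCc9ccccc9 | intermediate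
24 | phenol 8 bearing at one ortho carbon the chain CH2–CH(OMOM)–CH(OTBS)–[3,4-bis(benzyloxy)-5-(methoxymethoxy)phenyl]; C3' R, C2' R, syn | COCOc1cc([C@@H](O[Si](C)(C)C(C)(C)C)[C@H](OCOC)Cc3c(O)cc(OCc9ccccc9)c([C@H]4c5c(OCc9ccccc9)cc(OCc9ccccc9)cc5O[C@H](c5ccc(OCc9ccccc9)c(OCc9ccccc9)c5)[C@@H]4OCc9ccccc9)c3OCc9ccccc9)cc(OCc9ccccc9)c1OCc9ccccc9 | intermediate
25 | trifluoromethanesulfonate of phenol 24 | COCOc1cc([C@@H](O[Si](C)(C)C(C)(C)C)[C@H](OCOC)Cc3c(OS(=O)(=O)C(F)(F)F)cc(OCc9ccccc9)c([C@H]4c5c(OCc9ccccc9)cc(OCc9ccccc9)cc5O[C@H](c5ccc(OCc9ccccc9)c(OCc9ccccc9)c5)[C@@H]4OCc9ccccc9)c3OCc9ccccc9)cc(OCc9ccccc9)c1OCc9ccccc9 | intermediate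
26 | ring D aryl triflate (triflate para to the epicatechin-4β-yl carbon) with the ortho chain CH2–CH(OMOM)–CH(OH)–[3,4-bis(benzyloxy)-5-(methoxymethoxy)phenyl]; C3' R, C2' R, syn | COCOc1cc([C@@H](O)[C@H](OCOC)Cc3c(OS(=O)(=O)C(F)(F)F)cc(OCc9ccccc9)c([C@H]4c5c(OCc9ccccc9)cc(OCc9ccccc9)cc5O[C@H](c5ccc(OCc9ccccc9)c(OCc9ccccc9)c5)[C@@H]4OCc9ccccc9)c3OCc9ccccc9)cc(OCc9ccccc9)c1OCc9ccccc9 | intermediate
27 | 3,5,7,3',4'-penta-O-benzylepicatechin-(4β→6)-5,7,4',5'-tetra-O-benzyl-3,3'-bis-O-(methoxymethyl)epigallocatechin (ring F 2R,3R, cis) | COCOc1cc([C@H]2Oc3cc(OCc9ccccc9)c([C@H]4c5c(OCc9ccccc9)cc(OCc9ccccc9)cc5O[C@H](c5ccc(OCc9ccccc9)c(OCc9ccccc9)c5)[C@@H]4OCc9ccccc9)c(OCc9ccccc9)c3C[C@H]2OCOC)cc(OCc9ccccc9)c1OCc9ccccc9 | intermediate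
28 | ring E trimethylsilyl ether and O3' (2,2'-bipyridin-1-ium-1-yl)methyl ether of 29, triflate salt (formed in the flask) | C[Si](C)(C)Oc1cc([C@H]2Oc3cc(OCc9ccccc9)c([C@H]4c5c(OCc9ccccc9)cc(OCc9ccccc9)cc5O[C@H](c5ccc(OCc9ccccc9)c(OCc9ccccc9)c5)[C@@H]4OCc9ccccc9)c(OCc9ccccc9)c3C[C@H]2OC[n+]2ccccc2-c2ccccn2)cc(OCc9ccccc9)c1OCc9ccccc9.[O-]S(=O)(=O)C(F)(F)F | intermediate
29 | 3,5,7,3',4'-penta-O-benzylepicatechin-(4β→6)-5,7,4',5'-tetra-O-benzylepigallocatechin (free C3' alcohol and one free ring E phenol) | Oc1cc([C@H]2Oc3cc(OCc9ccccc9)c([C@H]4c5c(OCc9ccccc9)cc(OCc9ccccc9)cc5O[C@H](c5ccc(OCc9ccccc9)c(OCc9ccccc9)c5)[C@@H]4OCc9ccccc9)c(OCc9ccccc9)c3C[C@H]2O)cc(OCc9ccccc9)c1OCc9ccccc9 | intermediate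
30 | 3,4,5-tris(benzyloxy)benzoic acid | O=C(O)c1cc(OCc2ccccc2)c(OCc2ccccc2)c(OCc2ccccc2)c1 | starting material
31 | pentadeca-O-benzyl derivative of 32 (bis-tri-O-benzylgalloyl ester of 29) | O=C(Oc1cc([C@H]2Oc3cc(OCc9ccccc9)c([C@H]4c5c(OCc9ccccc9)cc(OCc9ccccc9)cc5O[C@H](c5ccc(OCc9ccccc9)c(OCc9ccccc9)c5)[C@@H]4OCc9ccccc9)c(OCc9ccccc9)c3C[C@H]2OC(=O)c2cc(OCc9ccccc9)c(OCc9ccccc9)c(OCc9ccccc9)c2)cc(OCc9ccccc9)c1OCc9ccccc9)c1cc(OCc9ccccc9)c(OCc9ccccc9)c(OCc9ccccc9)c1 | intermediate
32 | (–)-epicatechin-(4β→6)-(–)-epigallocatechin 3,3'-di-O-gallate (galloyl on O3' and O3'' in the numbering used here) | O=C(Oc1cc([C@H]2Oc3cc(O)c([C@H]4c5c(O)cc(O)cc5O[C@H](c5ccc(O)c(O)c5)[C@@H]4O)c(O)c3C[C@H]2OC(=O)c2cc(O)c(O)c(O)c2)cc(O)c1O)c1cc(O)c(O)c(O)c1 | target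

## Step count and least certain steps

Total: 22 steps. Longest linear sequence: 15 steps from methyl gallate (steps 7, 8, 9, 10, 12, 13, 14, 15, 16, 17, 18, 19, 20, 21, 22).

**Step 19 (key step).** The likely failure is β-hydride elimination from the palladium alkoxide outrunning C–O reductive elimination, because the electron-rich aryl group slows the latter. This would oxidise C2' and reduce the triflate carbon. Sulfur–oxygen cleavage of the triflate by base is a second loss channel. Fallback by double inversion, with no metal: starting from 26, a Mitsunobu reaction with 4-nitrobenzoic acid (PPh3, DIAD) should invert C2' and give the anti 4-nitrobenzoate F1. Et4NOH in dioxane would then cleave both the ester and the aryl triflate to the anti alcohol with free ring D phenol F2. An intramolecular Mitsunobu etherification (PPh3, DIAD) would close ring F with a second inversion at C2' and rejoin the route at 27.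

**Step 5.** The likely failure is poor regioselectivity: attack at a carbon ortho to the silyloxy group if the silyl group screens less than assumed. Self-condensation of 4 is the second risk. Fallback with regiochemistry fixed by threefold symmetry: starting from 4, Friedel–Crafts reaction with excess phloroglucinol (BF3·OEt2, THF/CH2Cl2) can give only one product, the triol F3. i-Pr3SiCl and imidazole should silylate the unhindered hydroxyl para to the flavanyl group and give the monosilyl ether F4. Benzylation of the two remaining phenols (BnBr, K2CO3, acetone) returns to the route at 7.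

**Step 15.** The likely failures are slow C–C bond formation at the hindered ortho carbon and enolisation of aldehyde 21 by the basic phenoxide, which would erode the C3' configuration. Fallback with a boron template under weakly acidic conditions: starting from 8 and 21, PhB(OH)2 with catalytic propionic acid in refluxing benzene with removal of water should give the 2-phenyl-4H-1,3,2-benzodioxaborin F5. Its benzylic C–O bond is then reduced with Et3SiH and CF3CO2H, so this path bypasses 23 and rejoins the route at 24.

**Step 16.** The likely failures are loss of the aryl MOM or the silyl ether under acid, capture of the C4' cation by ring E in an intramolecular Friedel–Crafts reaction, and proton loss from C3' to an enol ether. Fallback under basic conditions: starting from 23, Ac2O, pyridine and DMAP should give the diacetate F6. NaBH4 in EtOH/THF then removes the aryl acetate, the phenoxide expels the benzylic acetate, and hydride adds to the resulting ortho-quinone methide, which returns to the route at 24.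

## Further compounds

F1 | step 19 | anti 4-nitrobenzoate of 26 (C2' inverted, aryl triflate retained) | COCOc1cc([C@H](OC(=O)c2ccc(cc2)[N+](=O)[O-])[C@H](OCOC)Cc3c(OS(=O)(=O)C(F)(F)F)cc(OCc9ccccc9)c([C@H]4c5c(OCc9ccccc9)cc(OCc9ccccc9)cc5O[C@H](c5ccc(OCc9ccccc9)c(OCc9ccccc9)c5)[C@@H]4OCc9ccccc9)c3OCc9ccccc9)cc(OCc9ccccc9)c1OCc9ccccc9
F2 | step 19 | anti alcohol with free ring D phenol (C2' epimer of 26 without the triflyl group) | COCOc1cc([C@H](O)[C@H](OCOC)Cc3c(O)cc(OCc9ccccc9)c([C@H]4c5c(OCc9ccccc9)cc(OCc9ccccc9)cc5O[C@H](c5ccc(OCc9ccccc9)c(OCc9ccccc9)c5)[C@@H]4OCc9ccccc9)c3OCc9ccccc9)cc(OCc9ccccc9)c1OCc9ccccc9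
F3 | step 5 | 2-(3,5,7,3',4'-penta-O-benzylepicatechin-4β-yl)benzene-1,3,5-triol | Oc1cc(O)c([C@H]4c5c(OCc9ccccc9)cc(OCc9ccccc9)cc5O[C@H](c5ccc(OCc9ccccc9)c(OCc9ccccc9)c5)[C@@H]4OCc9ccccc9)c(O)c1
F4 | step 5 | 2-(3,5,7,3',4'-penta-O-benzylepicatechin-4β-yl)-5-(triisopropylsilyloxy)benzene-1,3-diol | CC(C)[Si](C(C)C)(C(C)C)Oc1cc(O)c([C@H]4c5c(OCc9ccccc9)cc(OCc9ccccc9)cc5O[C@H](c5ccc(OCc9ccccc9)c(OCc9ccccc9)c5)[C@@H]4OCc9ccccc9)c(O)c1
F5 | step 15 | 2-phenyl-4H-1,3,2-benzodioxaborin from 8 and 21 (boron bridges the ring D oxygen and the C4' oxygen; C4' epimers) | COCOc1cc([C@@H](O[Si](C)(C)C(C)(C)C)[C@H](OCOC)C2OB(c6ccccc6)Oc3cc(OCc9ccccc9)c([C@H]4c5c(OCc9ccccc9)cc(OCc9ccccc9)cc5O[C@H](c5ccc(OCc9ccccc9)c(OCc9ccccc9)c5)[C@@H]4OCc9ccccc9)c(OCc9ccccc9)c32)cc(OCc9ccccc9)c1OCc9ccccc9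
F6 | step 16 | diacetate of 23 (ring D aryl acetate and C4' benzylic acetate) | COCOc1cc([C@@H](O[Si](C)(C)C(C)(C)C)[C@H](OCOC)C(OC(C)=O)c3c(OC(C)=O)cc(OCc9ccccc9)c([C@H]4c5c(OCc9ccccc9)cc(OCc9ccccc9)cc5O[C@H](c5ccc(OCc9ccccc9)c(OCc9ccccc9)c5)[C@@H]4OCc9ccccc9)c3OCc9ccccc9)cc(OCc9ccccc9)c1OCc9ccccc9
A1 | alternative 1 | protected dimer with both tri-O-benzylgalloyl esters, free C5' hydroxyl and C7' triisopropylsilyl ether | O=C(Oc1cc([C@H]2Oc3cc(O[Si](C(C)C)(C(C)C)C(C)C)c([C@H]4c5c(OCc9ccccc9)cc(OCc9ccccc9)cc5O[C@H](c5ccc(OCc9ccccc9)c(OCc9ccccc9)c5)[C@@H]4OCc9ccccc9)c(O)c3C[C@H]2OC(=O)c2cc(OCc9ccccc9)c(OCc9ccccc9)c(OCc9ccccc9)c2)cc(OCc9ccccc9)c1OCc9ccccc9)c1cc(OCc9ccccc9)c(OCc9ccccc9)c(OCc9ccccc9)c1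
A2 | alternative 1 | ring F-fused 3-alkoxycyclobutenone (2-oxabicyclo[4.2.0]oct-1(8)-en-7-one) carrying ring E and both tri-O-benzylgalloyl esters | O=C1C=C2O[C@H](c3cc(OC(=O)c4cc(OCc9ccccc9)c(OCc9ccccc9)c(OCc9ccccc9)c4)c(OCc9ccccc9)c(OCc9ccccc9)c3)[C@H](OC(=O)c3cc(OCc9ccccc9)c(OCc9ccccc9)c(OCc9ccccc9)c3)CC12
A3 | alternative 1 | 4β-[(triisopropylsilyloxy)ethynyl]-3,5,7,3',4'-penta-O-benzylepicatechin | CC(C)[Si](C(C)C)(C(C)C)OC#C[C@H]4c5c(OCc9ccccc9)cc(OCc9ccccc9)cc5O[C@H](c5ccc(OCc9ccccc9)c(OCc9ccccc9)c5)[C@@H]4OCc9ccccc9
A4 | alternative 2 | 4β→6 dimer with a pinacolboryl group at upper C3 (2,3-cis, 3,4-trans) and silyl-protected lower unit | CC(C)(C)[Si](C)(C)Oc1cc([C@H]2Oc3cc(OCc9ccccc9)c([C@H]4c5c(OCc9ccccc9)cc(OCc9ccccc9)cc5O[C@H](c5ccc(OCc9ccccc9)c(OCc9ccccc9)c5)[C@@H]4B6OC(C)(C)C(C)(C)O6)c(OCc9ccccc9)c3C[C@H]2O[Si](C)(C)C(C)(C)C)cc(OCc9ccccc9)c1OCc9ccccc9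
A5 | alternative 2 | ortho-hydroxy diarylcarbinol joining ring A to C6' of the silyl-protected lower flavan | CC(C)(C)[Si](C)(C)Oc1cc([C@H]2Oc3cc(OCc9ccccc9)c(C(O)c5c(O)cc(OCc9ccccc9)cc5OCc9ccccc9)c(OCc9ccccc9)c3C[C@H]2O[Si](C)(C)C(C)(C)C)cc(OCc9ccccc9)c1OCc9ccccc9
A6 | alternative 2 | ring A ortho-quinone methide formed from A5 by loss of water | CC(C)(C)[Si](C)(C)Oc1cc([C@H]2Oc3cc(OCc9ccccc9)c(C=C5C(=O)C=C(OCc9ccccc9)C=C5OCc9ccccc9)c(OCc9ccccc9)c3C[C@H]2O[Si](C)(C)C(C)(C)C)cc(OCc9ccccc9)c1OCc9ccccc9
A7 | alternative 2 | (Z)-2-[3,4-bis(benzyloxy)phenyl]vinylboronic acid pinacol ester | CC1(C)OB(/C=C\c2ccc(OCc3ccccc3)c(OCc3ccccc3)c2)OC1(C)C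
A8 | alternative 3 | 4β→6 dimer whose ring F is a 2'-hydroxy (hemiketal) flavan-3'-ol, one C2' anomer drawn | CC(C)(C)[Si](C)(C)Oc1cc([C@]2(O)Oc3cc(OCc9ccccc9)c([C@H]4c5c(OCc9ccccc9)cc(OCc9ccccc9)cc5O[C@H](c5ccc(OCc9ccccc9)c(OCc9ccccc9)c5)[C@@H]4OCc9ccccc9)c(OCc9ccccc9)c3C[C@H]2O)cc(OCc9ccccc9)c1OCc9ccccc9
A9 | alternative 3 | ring D lactol (2,3-dihydrobenzofuran-2-ol) carrying the penta-O-benzylepicatechin-4β-yl group | OC1Cc2c(O1)cc(OCc9ccccc9)c([C@H]4c5c(OCc9ccccc9)cc(OCc9ccccc9)cc5O[C@H](c5ccc(OCc9ccccc9)c(OCc9ccccc9)c5)[C@@H]4OCc9ccccc9)c2OCc9ccccc9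
A10 | alternative 3 | 3,4-bis(benzyloxy)-5-(tert-butyldimethylsilyloxy)benzaldehyde | CC(C)(C)[Si](C)(C)Oc1cc(C=O)cc(OCc2ccccc2)c1OCc2ccccc2
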